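**Plan**
- Retrosynthesis first cuts the two ester C6–O bonds, giving the C10 diacid and two molecules of one bicyclic amino alcohol. In the bicycle it then cuts the C7–C7a bond of the cyclopentane and the C4a–C5 bond to the pyridine-derived ring.
- Enabling feature: C7 sits next to the oxygen-bearing C6 and is bonded to C7a, the β-carbon of the N2–C1 unit of the piperidine ring. An electrophilic C7 ketoester radical and a C1=C7a enecarbamate are therefore polarity-matched.
- Forward: the six-membered ring comes from 3-picoline by dearomative C4 alkylation, the five-membered ring closes second by anodic radical annulation, and the diacid chain from geranyl acetate is joined last by double Mitsunobu esterification.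
- Stereochemistry: C4a from the catalyst-controlled dearomatisation; C7a from the enforced cis closure; C4 from convex-face hydrogenation; C7 by equilibration after decarboxylation; C6 by hydride reduction then Mitsunobu inversion; both E alkenes from geranyl acetate.

Key step: step 4

Remark: cyclopenta[c]pyridine numbering (C1, N2, C3, C4, C4a, C5, C6, C7, C7a) is used for the bicycle and carried back to its precursors; stereocentres that are later removed or equilibrated carry no descriptor; the catalyst antipode that gives the (R)-adduct 8 is assumed to be identified in a first screen.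

Step 1
Reactants: 1 methyl 2-methyl-3-oxobutanoate
Product: 2 methyl 2-methyl-3-(trimethylsilyloxy)but-2-enoate (E/Z mixture)
Conditions: Me3SiCl, Et3N, pentane, rt
Reagents that add atoms: chlorotrimethylsilane C[Si](C)(C)Cl
Why: Soft enolisation of the β-ketoester by Et3N and O-silylation gives the conjugated silyl enol ether, the standard first stage of a Chan-type diene synthesis; no stereocentre is formed.

Step 2
Reactants: 2 methyl 2-methyl-3-(trimethylsilyloxy)but-2-enoate
Product: 3 1-methoxy-2-methyl-1,3-bis(trimethylsilyloxy)buta-1,3-diene (E/Z mixture)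
Conditions: LiN(iPr)2, THF, −78 °C; then Me3SiCl, −78 °C to rt
Reagents that add atoms: chlorotrimethylsilane C[Si](C)(C)Cl
Why: Kinetic γ-deprotonation of the vinylogous ester and O-silylation of the dienolate (Chan–Molander procedure) should give the 1,3-bis(silyloxy)diene, whose terminal CH2 is the nucleophilic carbon.

Step 3
Reactants: 4 3-methylpyridine; 5 methyl chloroformate; 3 1-methoxy-2-methyl-1,3-bis(trimethylsilyloxy)buta-1,3-diene
Product: 8 methyl (4R)-4-(4-methoxy-3-methyl-2,4-dioxobutyl)-3-methyl-4H-pyridine-1-carboxylate, via 1-(methoxycarbonyl)-3-methylpyridinium chloride 6 (not isolated), via silyl enol ether adduct 7 (not isolated)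
Conditions: 4, 5, MTBE, 0 °C; then chiral tetrakis(1,2,3-triazole) hydrogen-bond-donor catalyst on a trans-cyclohexane-1,2-diamine core (10 mol %), 3, −78 °C; aq. citric acid work-up
Reagents that add atoms: none
Why: Proposed new method: the chiral donor binds the chloride of the preformed N-acylpyridinium ion pair, so the soft terminal carbon of the bis-silyl dienolate should add to one face of C4 (the site silyl enol ethers prefer over C2 and C6) and set the later C4a centre as R; the closest known reaction types are the uncatalysed C4 addition of silyl enol ethers to N-alkoxycarbonylpyridinium chlorides and the anion-binding-catalysed enantioselective acyl-Mannich dearomatisation of pyridines and isoquinolines with silyl ketene acetals.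

Step 4
Reactants: 8 methyl (4R)-4-(4-methoxy-3-methyl-2,4-dioxobutyl)-3-methyl-4H-pyridine-1-carboxylate
Product: 9 dimethyl (4aR,7aR)-1-methoxy-4,7-dimethyl-6-oxo-1,4a,5,6,7,7a-hexahydro-2H-cyclopenta[c]pyridine-2,7-dicarboxylate (cis-fused; epimers at C1 and C7)
Conditions: Fe(C5H5)2 (10 mol %), LiOMe (0.3 equiv), nBu4NBF4, MeOH/THF, reticulated vitreous carbon anode, Pt cathode, undivided cell, constant current, 40 °C
Reagents that add atoms: methanol CO
Why: Proposed new method: anodically formed ferrocenium (trivalent iron) should oxidise the lithium enolate of the β-ketoester at a potential well below that of the enecarbamates, giving an electrophilic tertiary C7 radical that adds to the electron-rich, unsubstituted enecarbamate carbon C7a; the α-amido C1 radical is then oxidised to the N-acyliminium ion and captured by methanol while protons are reduced at the cathode. The closest known reaction type is the ferrocene-mediated electrochemical oxidative radical cyclisation of 1,3-dicarbonyl compounds onto alkenes, here extended to an enecarbamate acceptor. The cyclopentanone closes in a 5-exo-trig mode through the new C7–C7a bond. C7a is controlled by C4a, because the tether hangs from C4a and can reach only the same face, so the ring fusion must be cis; C1 and C7 form as mixtures that steps 5 and 7 remove. The step needs attack at C7a and not at C4, and the methyl group on C4 should secure this because closure there would join two fully substituted carbons.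

Step 5
Reactants: 9 dimethyl (4aR,7aR)-1-methoxy-4,7-dimethyl-6-oxo-1,4a,5,6,7,7a-hexahydro-2H-cyclopenta[c]pyridine-2,7-dicarboxylate
Product: 10 dimethyl (4aR,7aR)-4,7-dimethyl-6-oxo-1,4a,5,6,7,7a-hexahydro-2H-cyclopenta[c]pyridine-2,7-dicarboxylate (C7 epimers)
Conditions: Et3SiH, BF3·OEt2, CH2Cl2, −78 °C
Reagents that add atoms: none
Why: BF3·OEt2 ionises the N,O-acetal to the N-acyliminium ion and Et3SiH reduces it to the C1 methylene (ionic reduction of an α-methoxy carbamate); at −78 °C without protic acid the C3=C4 enecarbamate and the ketone should be left untouched.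

Step 6
Reactants: 10 dimethyl (4aR,7aR)-4,7-dimethyl-6-oxo-1,4a,5,6,7,7a-hexahydro-2H-cyclopenta[c]pyridine-2,7-dicarboxylate
Product: 11 dimethyl (4R,4aS,7aR)-4,7-dimethyl-6-oxooctahydro-2H-cyclopenta[c]pyridine-2,7-dicarboxylate (C7 epimers)
Conditions: H2 (5 bar), Pd/C (10 wt %), EtOAc, rt
Reagents that add atoms: none
Why: Heterogeneous hydrogenation of the trisubstituted enecarbamate should deliver hydrogen from the convex face of the cis-fused bicycle, the face of H4a and H7a, setting C4 as R with its methyl group cis to C5.

Step 7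
Reactants: 11 dimethyl (4R,4aS,7aR)-4,7-dimethyl-6-oxooctahydro-2H-cyclopenta[c]pyridine-2,7-dicarboxylate
Product: 12 methyl (4R,4aS,7S,7aR)-4,7-dimethyl-6-oxooctahydro-2H-cyclopenta[c]pyridine-2-carboxylate
Conditions: LiCl, H2O, DMSO, 150 °C
Reagents that add atoms: none
Why: Krapcho dealkoxycarbonylation removes the activated C7 ester, and under the hot, weakly basic conditions C7 should equilibrate through the enol to the more stable epimer with the methyl group on the convex face, trans to the C7a–C1 bond (7S).

Step 8
Reactants: 12 methyl (4R,4aS,7S,7aR)-4,7-dimethyl-6-oxooctahydro-2H-cyclopenta[c]pyridine-2-carboxylate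
Product: 14 (4R,4aS,6S,7S,7aR)-2,4,7-trimethyloctahydro-1H-cyclopenta[c]pyridin-6-ol, via hydroxy carbamate 13 (not isolated)
Conditions: LiAlH4, THF, −78 °C to reflux; aq. NaOH work-up
Reagents that add atoms: none
Why: Hydride should attack the cyclopentanone at low temperature from the convex face, away from the piperidine ring and its C4 methyl group, placing the hydroxyl on the concave face trans to the C7 methyl (6S); on heating the methyl carbamate is reduced to the N-methyl group (LiAlH4 reduction of ketone and carbamate).

Step 9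
Reactants: 15 geranyl acetate
Product: 16 (2E,6E)-8-hydroxy-3,7-dimethylocta-2,6-dien-1-yl acetate
Conditions: SeO2 (cat.), t-BuOOH, salicylic acid (cat.), CH2Cl2, rt
Reagents that add atoms: selenium dioxide O=[Se]=O (catalytic oxygen carrier); tert-butyl hydroperoxide CC(C)(C)OO (terminal oxidant)
Why: Catalytic SeO2 allylic oxidation (ene reaction then [2,3]-sigmatropic shift, Sharpless conditions) is selective for the E-methyl group of the electron-rich terminal alkene, so the acetate-deactivated alkene is spared and the new alkene geometry is E.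

Step 10
Reactants: 16 (2E,6E)-8-hydroxy-3,7-dimethylocta-2,6-dien-1-yl acetate
Product: 17 (2E,6E)-2,6-dimethylocta-2,6-diene-1,8-diol
Conditions: K2CO3, MeOH, rt
Reagents that add atoms: none
Why: Base-catalysed methanolysis (transesterification) removes the acetate without touching either alkene.

Step 11
Reactants: 17 (2E,6E)-2,6-dimethylocta-2,6-diene-1,8-diol
Product: 18 (2E,6E)-2,6-dimethylocta-2,6-dienedial
Conditions: MnO2, CH2Cl2, rt
Reagents that add atoms: none
Why: MnO2 oxidises both allylic primary alcohols to the enals without over-oxidation and should keep the E geometry.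

Step 12
Reactants: 18 (2E,6E)-2,6-dimethylocta-2,6-dienedial
Product: 19 (2E,6E)-2,6-dimethylocta-2,6-dienedioic acid
Conditions: NaClO2, NaH2PO4, 2-methyl-2-butene, t-BuOH/H2O, rt
Reagents that add atoms: sodium chlorite [Na+].[O-]Cl=O
Why: Pinnick oxidation converts both enals into acids under buffered conditions, the alkene scavenger removing hypochlorous acid so that the trisubstituted alkenes survive.

Step 13
Reactants: 14 (4R,4aS,6S,7S,7aR)-2,4,7-trimethyloctahydro-1H-cyclopenta[c]pyridin-6-ol (2.2 equiv); 19 (2E,6E)-2,6-dimethylocta-2,6-dienedioic acid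
Product: 20 bis[(4R,4aS,6R,7S,7aR)-2,4,7-trimethyloctahydro-1H-cyclopenta[c]pyridin-6-yl] (2E,6E)-2,6-dimethylocta-2,6-dienedioate
Conditions: PPh3, DIAD, THF, 0 °C to rt
Reagents that add atoms: none
Why: Double Mitsunobu esterification: each carboxylate displaces the oxyphosphonium-activated C6 oxygen in an SN2 process with inversion, turning 6S into the 6R ester configuration of the target while the amines and E alkenes are unchanged.

**Compound list**
1 | methyl 2-methyl-3-oxobutanoate | COC(=O)C(C)C(C)=O | starting material
2 | methyl 2-methyl-3-(trimethylsilyloxy)but-2-enoate (E/Z mixture) | COC(=O)C(C)=C(C)O[Si](C)(C)C | intermediate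
3 | 1-methoxy-2-methyl-1,3-bis(trimethylsilyloxy)buta-1,3-diene (E/Z mixture) | COC(O[Si](C)(C)C)=C(C)C(=C)O[Si](C)(C)C | intermediate
4 | 3-methylpyridine | Cc1cccnc1 | starting material
5 | methyl chloroformate | COC(=O)Cl | starting material
6 | 1-(methoxycarbonyl)-3-methylpyridinium chloride | COC(=O)[n+]1cccc(C)c1.[Cl-] | intermediate
7 | methyl (4R)-4-[4-methoxy-3-methyl-4-oxo-2-(trimethylsilyloxy)but-2-en-1-yl]-3-methyl-4H-pyridine-1-carboxylate (silyl enol ether adduct) | COC(=O)C(C)=C(O[Si](C)(C)C)C[C@@H]1C=CN(C(=O)OC)C=C1C | intermediate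
8 | methyl (4R)-4-(4-methoxy-3-methyl-2,4-dioxobutyl)-3-methyl-4H-pyridine-1-carboxylate (side-chain epimers) | COC(=O)C(C)C(=O)C[C@@H]1C=CN(C(=O)OC)C=C1C | intermediate
9 | dimethyl (4aR,7aR)-1-methoxy-4,7-dimethyl-6-oxo-1,4a,5,6,7,7a-hexahydro-2H-cyclopenta[c]pyridine-2,7-dicarboxylate (epimers at C1 and C7) | O=C1C[C@@H]2[C@@H](C(OC)N(C(=O)OC)C=C2C)C1(C)C(=O)OC | intermediate
10 | dimethyl (4aR,7aR)-4,7-dimethyl-6-oxo-1,4a,5,6,7,7a-hexahydro-2H-cyclopenta[c]pyridine-2,7-dicarboxylate (C7 epimers) | O=C1C[C@@H]2[C@@H](CN(C(=O)OC)C=C2C)C1(C)C(=O)OC | intermediate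
11 | dimethyl (4R,4aS,7aR)-4,7-dimethyl-6-oxooctahydro-2H-cyclopenta[c]pyridine-2,7-dicarboxylate (C7 epimers) | O=C1C[C@@H]2[C@@H](CN(C(=O)OC)C[C@@H]2C)C1(C)C(=O)OC | intermediate
12 | methyl (4R,4aS,7S,7aR)-4,7-dimethyl-6-oxooctahydro-2H-cyclopenta[c]pyridine-2-carboxylate | O=C1C[C@@H]2[C@@H](CN(C(=O)OC)C[C@@H]2C)[C@@H]1C | intermediate
13 | methyl (4R,4aS,6S,7S,7aR)-6-hydroxy-4,7-dimethyloctahydro-2H-cyclopenta[c]pyridine-2-carboxylate (hydroxy carbamate) | O[C@H]1C[C@@H]2[C@@H](CN(C(=O)OC)C[C@@H]2C)[C@@H]1C | intermediate
14 | (4R,4aS,6S,7S,7aR)-2,4,7-trimethyloctahydro-1H-cyclopenta[c]pyridin-6-ol | O[C@H]1C[C@@H]2[C@@H](CN(C)C[C@@H]2C)[C@@H]1C | intermediate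
15 | geranyl acetate | CC(C)=CCC/C(C)=C/COC(C)=O | starting material
16 | (2E,6E)-8-hydroxy-3,7-dimethylocta-2,6-dien-1-yl acetate | CC(=O)OC/C=C(\C)CC/C=C(\C)CO | intermediate
17 | (2E,6E)-2,6-dimethylocta-2,6-diene-1,8-diol | OC/C=C(\C)CC/C=C(\C)CO | intermediate
18 | (2E,6E)-2,6-dimethylocta-2,6-dienedial | O=C/C=C(\C)CC/C=C(\C)C=O | intermediate
19 | (2E,6E)-2,6-dimethylocta-2,6-dienedioic acid | OC(=O)/C=C(\C)CC/C=C(\C)C(O)=O | intermediate
20 | bis[(4R,4aS,6R,7S,7aR)-2,4,7-trimethyloctahydro-1H-cyclopenta[c]pyridin-6-yl] (2E,6E)-2,6-dimethylocta-2,6-dienedioate | C/C(=C\C(=O)O[C@@H]1C[C@@H]2[C@@H](CN(C)C[C@@H]2C)[C@@H]1C)CC/C=C(\C)C(=O)O[C@@H]1C[C@@H]2[C@@H](CN(C)C[C@@H]2C)[C@@H]1C | target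

Total steps: 13
Longest linear sequence: 9 steps (steps 1 to 8, then step 13)

**Steps most likely to fail**

Step 4. The dihydropyridine may be oxidised directly at the anode and aromatise, the radical may close onto the methyl-bearing alkene, or the C1 cation may lose a proton before methanol captures it. The fallback sets out from 8 and replaces mediated electrolysis by the known Mn(OAc)3-based oxidative free-radical cyclisation of unsaturated β-ketoesters. With Mn(OAc)3·2H2O and Cu(OAc)2·H2O in acetic acid at rt, the enolate bound to trivalent manganese gives the same C7 radical and the same 5-exo closure, divalent copper oxidises the C1 radical, and acetate capture should give dimethyl (4aR,7aR)-1-acetoxy-4,7-dimethyl-6-oxo-1,4a,5,6,7,7a-hexahydro-2H-cyclopenta[c]pyridine-2,7-dicarboxylate F3. Treatment of this acetate with Et3SiH and BF3·OEt2 in CH2Cl2 at −78 °C returns to the route at 10.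

Step 3. The dienolate may add at C2 or C6 and not at C4, or the bound chloride may give weak enantiofacial control. The fallback sets out from 3, 4 and 5 and gives up asymmetric catalysis for a racemate resolution. The uncatalysed coupling in CH2Cl2 at −78 °C to 0 °C, which follows the known C4-selective addition of silyl enol ethers to N-alkoxycarbonylpyridinium chlorides, should give racemic methyl 4-(4-methoxy-3-methyl-2,4-dioxobutyl)-3-methyl-4H-pyridine-1-carboxylate F1. Preparative chromatography on a polysaccharide carbamate chiral stationary phase in supercritical CO2 then separates the enantiomers. The (R)-enantiomer is 8, where the route is rejoined, and methyl (4S)-4-(4-methoxy-3-methyl-2,4-dioxobutyl)-3-methyl-4H-pyridine-1-carboxylate F2 is set aside.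

Step 13. The second esterification may stall, or the activated C6 oxygen next to the C7 methyl group may eliminate to the cyclopentene. The fallback sets out from 14 and separates inversion from ester formation. A Mitsunobu reaction with the small, more acidic 4-nitrobenzoic acid (PPh3, DIAD, THF) should give the inverted (4R,4aS,6R,7S,7aR)-2,4,7-trimethyloctahydro-1H-cyclopenta[c]pyridin-6-yl 4-nitrobenzoate F4. Methanolysis with K2CO3 in MeOH then gives (4R,4aS,6R,7S,7aR)-2,4,7-trimethyloctahydro-1H-cyclopenta[c]pyridin-6-ol F5. Diacid 19 is activated with 2,4,6-trichlorobenzoyl chloride and Et3N as the bis(2,4,6-trichlorobenzoic) mixed anhydride F6. This acylates two equivalents of F5 in the presence of DMAP in toluene (Yamaguchi esterification, retention at C6) and returns to the route at 20.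

**Further compounds**
F1 | step 3 | racemic methyl 4-(4-methoxy-3-methyl-2,4-dioxobutyl)-3-methyl-4H-pyridine-1-carboxylate | COC(=O)C(C)C(=O)CC1C=CN(C(=O)OC)C=C1C
F2 | step 3 | methyl (4S)-4-(4-methoxy-3-methyl-2,4-dioxobutyl)-3-methyl-4H-pyridine-1-carboxylate | COC(=O)C(C)C(=O)C[C@H]1C=CN(C(=O)OC)C=C1C
F3 | step 4 | dimethyl (4aR,7aR)-1-acetoxy-4,7-dimethyl-6-oxo-1,4a,5,6,7,7a-hexahydro-2H-cyclopenta[c]pyridine-2,7-dicarboxylate (epimers at C1 and C7) | O=C1C[C@@H]2[C@@H](C(OC(C)=O)N(C(=O)OC)C=C2C)C1(C)C(=O)OC
F4 | step 13 | (4R,4aS,6R,7S,7aR)-2,4,7-trimethyloctahydro-1H-cyclopenta[c]pyridin-6-yl 4-nitrobenzoate | O=C(O[C@@H]1C[C@@H]2[C@@H](CN(C)C[C@@H]2C)[C@@H]1C)c1ccc(cc1)[N+](=O)[O-]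
F5 | step 13 | (4R,4aS,6R,7S,7aR)-2,4,7-trimethyloctahydro-1H-cyclopenta[c]pyridin-6-ol | O[C@@H]1C[C@@H]2[C@@H](CN(C)C[C@@H]2C)[C@@H]1C
F6 | step 13 | bis(2,4,6-trichlorobenzoic) mixed anhydride of (2E,6E)-2,6-dimethylocta-2,6-dienedioic acid | O=C(OC(=O)c1c(Cl)cc(Cl)cc1Cl)/C=C(\C)CC/C=C(\C)C(=O)OC(=O)c1c(Cl)cc(Cl)cc1Cl
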